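Retrosynthesis (azulene locants C1–C3, C3a, C4–C8, C8a; β = face of the C8a methyl): remove the C4 aroyl group and the C6 methylene, cut the C3–isopropyl bond back to a C3 ketone, then cut both cycloheptane bonds C3a–C4 and C8–C8a in one event.
Enabling feature: ring atoms C4–C8 carry oxygen at C4 and C7, with C8 a methylene beside quaternary C8a, which is a cyclopentane-1,3-dione enlarged by the two carbons C3a/C8a; the C3 oxygen sits 1,3 to C4 and can hold a silicon tether to the dione enol oxygen.
Order of rings: the cyclopentane is bought in as 3-methylcyclopent-2-enone; an intramolecular [2+2] photocycloaddition builds a cyclobutane (plus a temporary silaketal ring); retro-aldol opening of the cyclobutane then gives the seven-membered ring.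
Stereochemistry: a Corey–Bakshi–Shibata carbinol at C3 is relayed through the tether to quaternary C8a and then erased by oxidation; C3 is reset by Grignard addition anti to the C8a methyl, C3a by protonation to the trans fusion, C4 by hydroxyl-directed reduction, C7 by catalyst-controlled reduction.
Key step: step 3

Remark: α/β mean opposite to/same side as the C8a methyl; photoadducts 6 and 7 keep the azulene locants of the atoms they become; reagents named without a number are taken as purchased.

Step 1
Reactants: 1 3-methylcyclopent-2-en-1-one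
Product: 2 (R)-3-methylcyclopent-2-en-1-ol
Conditions: (S)-1-methyl-3,3-diphenyltetrahydro-1H,3H-pyrrolo[1,2-c][1,3,2]oxazaborole (10 mol%), catecholborane, toluene, −78 °C
Reagents that add atoms: none
Why: Corey–Bakshi–Shibata reduction, in which the ketone binds to the oxazaborolidine boron with the alkenyl arm as the large group, so that hydride from the coordinated borane should reach one carbonyl face and give the (R)-carbinol.

Step 2
Reactants: 2 (R)-3-methylcyclopent-2-en-1-ol; 3 cyclopentane-1,3-dione
Product: 5 3-({diisopropyl[(1R)-3-methylcyclopent-2-en-1-yloxy]silyl}oxy)cyclopent-2-en-1-one, via chlorosilyl ether 4 (not isolated)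
Conditions: iPr2SiCl2 (3 equiv), Et3N, CH2Cl2, −78 → 0 °C, excess silane removed in vacuo; then 3, Et3N, 4-(dimethylamino)pyridine (cat.), CH2Cl2, 0 °C
Reagents that add atoms: dichlorodiisopropylsilane CC(C)[Si](Cl)(Cl)C(C)C
Why: Sequential silyl ether formation on the dichlorosilane (temporary silaketal tether), where the excess of silane keeps the first substitution to one alkoxy group and the dione, reacting as its enol, is then silylated on oxygen to the vinylogous silyl ester without touching the C3 stereocenter.

Step 3
Reactants: 5 3-({diisopropyl[(1R)-3-methylcyclopent-2-en-1-yloxy]silyl}oxy)cyclopent-2-en-1-one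
Product: 6 silaketal-bridged cyclobutane photoadduct (3α,4α-(diisopropylsilylenedioxy)-8aβ-methyl-4,8-cyclodecahydroazulen-7-one; cyclobutane C3a–C4–C8–C8a cis-fused to both five-membered rings, which lie anti to each other)
Conditions: hν (λ ≥ 300 nm, Pyrex filter), degassed MeCN, 0.01 M, 0 °C
Reagents that add atoms: none
Why: De Mayo-type intramolecular enone–alkene [2+2] photocycloaddition: the triplet of the 3-silyloxy enone bonds through its oxygenated β-carbon (future C4) to the cyclopentene CH (future C3a), and the resulting 1,4-biradical (tertiary radical at future C8a, α-keto radical at future C8) collapses to the cyclobutane, so both bonds form in one photochemical event. The closest known reaction types are the de Mayo photocycloaddition of tethered enol derivatives of 1,3-diketones and enone–alkene photocycloadditions run through temporary silicon tethers. The 1,3-dioxa-2-silinane ring closes first in a 6-exo-trig radical mode, and the cyclobutane then closes by recombination of the 1,4-biradical, cis-fused to both five-membered rings. C8a, the only new stereocenter that survives, is controlled by the tether anchored on the C3 oxygen, which forces the enone onto the face of the C3–O bond and so puts the methyl on the opposite (β) face; C3a, C4 and C8 are formed cis by the suprafacial fusion but are later erased or become CH2. The step needs head-to-head regiochemistry (oxygenated enone carbon to the alkene CH) and one π-face; both are secured by the four-atom O–Si–O–C tether, whose length allows only the six-membered closure at the alkene carbon next to C3, while high dilution suppresses intermolecular dimerization.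

Step 4
Reactants: 6 silaketal-bridged cyclobutane photoadduct
Product: 8 cis-fused 3α-hydroxy-8aβ-methyloctahydroazulene-4,7-dione (H-3a β), via cyclobutanediol ketone 7 (not isolated)
Conditions: Bu4NF (2.2 equiv), AcOH (2.2 equiv), THF, 0 °C → rt
Reagents that add atoms: none
Why: Fluoride cleaves both Si–O bonds and the freed cyclobutanol, a strained β-hydroxy ketone, opens by retro-aldol (the fragmentation half of the de Mayo reaction) across the C4–C8 bond to the cycloheptane-1,4-dione, the acetic acid buffer keeping the C3 hydroxyl from eliminating and C8a being retained.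

Step 5
Reactants: 8 cis-fused 3α-hydroxy-8aβ-methyloctahydroazulene-4,7-dione
Product: 9 8aβ-methyloctahydroazulene-3,4,7-trione (C3a labile, largely enolized)
Conditions: 1,1,1-triacetoxy-1,1-dihydro-1,2-benziodoxol-3(1H)-one (Dess–Martin periodinane), CH2Cl2, rt
Reagents that add atoms: none
Why: Dess–Martin oxidation of the only carbinol gives the cyclic β-diketone, which erases the relay stereocenter at C3 and makes C3a configurationally labile while quaternary C8a is untouched.

Step 6
Reactants: 9 8aβ-methyloctahydroazulene-3,4,7-trione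
Product: 10 4,7-bis(tert-butyldimethylsilyloxy)-8aβ-methyl-2,5,8,8a-tetrahydroazulen-3(1H)-one (double bonds C3a=C4 and C6=C7)
Conditions: LiN(SiMe3)2 (2.1 equiv), THF, −78 °C; tBuMe2SiOTf (2.2 equiv), −78 → 0 °C; non-aqueous work-up, used crude
Reagents that add atoms: tert-butyldimethylsilyl trifluoromethanesulfonate CC(C)(C)[Si](C)(C)OS(=O)(=O)C(F)(F)F
Why: Double O-silylation of the dianion (β-diketonate plus the kinetic enolate of the isolated C7 ketone), in which the diketonate silyl group can shuttle between the two cis-held oxygens and should settle on the C4 oxygen, where the C3a=C4 double bond is exocyclic to the five-membered and endocyclic to the seven-membered ring, leaving C3 as the only free carbonyl and C7 masked as a silyl enol ether.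

Step 7
Reactants: 10 4,7-bis(tert-butyldimethylsilyloxy)-8aβ-methyl-2,5,8,8a-tetrahydroazulen-3(1H)-one
Product: 12 trans-fused 3β-hydroxy-3α-isopropyl-8aβ-methyloctahydroazulene-4,7-dione (H-3a α), via bis(silyl enol ether) carbinol 11 (not isolated)
Conditions: iPrMgCl (1.5 equiv), LaCl3·2LiCl (0.5 equiv), THF, −78 → −40 °C; then Bu4NF, AcOH, THF, 0 °C
Reagents that add atoms: isopropylmagnesium chloride CC(C)[Mg]Cl
Why: 1,2-Addition of the Grignard reagent, made less basic by LaCl3·2LiCl, to the vinylogous silyl ester carbonyl (first half of a Stork–Danheiser sequence) from the α-face, anti to the C8a methyl, sets C3 (isopropyl α, hydroxyl β), and buffered fluoride then frees both ketones without acid so that the aldol is kept and C3a is protonated to the trans fusion, in which the isopropyl group is cis to the small C3a hydrogen and the C3 hydroxyl can hydrogen-bond to the C4 carbonyl.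

Step 8
Reactants: 12 trans-fused 3β-hydroxy-3α-isopropyl-8aβ-methyloctahydroazulene-4,7-dione
Product: 13 trans-fused 3β,4α-dihydroxy-3α-isopropyl-8aβ-methyloctahydroazulen-7-one
Conditions: Me4NBH(OAc)3, MeCN/AcOH (1:1), −20 °C
Reagents that add atoms: none
Why: Evans–Saksena hydroxyl-directed reduction, in which the C3 hydroxyl exchanges onto boron and delivers hydride intramolecularly to the β-face of the C4 carbonyl to give the 1,3-anti diol (C4 hydroxyl α), while the C7 ketone, lacking a β-hydroxyl, is not reduced by the triacetoxyborohydride.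

Step 9
Reactants: 13 trans-fused 3β,4α-dihydroxy-3α-isopropyl-8aβ-methyloctahydroazulen-7-one; 14 4-acetoxybenzoyl chloride
Product: 15 3β-hydroxy-3α-isopropyl-8aβ-methyl-7-oxodecahydroazulen-4α-yl 4-acetoxybenzoate
Conditions: 14 (1.5 equiv), pyridine, 4-(dimethylamino)pyridine (cat.), CH2Cl2, 0 °C → rt
Reagents that add atoms: none
Why: Nucleophile-catalysed acylation in which only the secondary C4 hydroxyl reacts, the tertiary C3 hydroxyl being too hindered, and no stereocenter is touched.

Step 10
Reactants: 15 3β-hydroxy-3α-isopropyl-8aβ-methyl-7-oxodecahydroazulen-4α-yl 4-acetoxybenzoate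
Product: 16 3β-hydroxy-3α-isopropyl-8aβ-methyl-6-methylidene-7-oxodecahydroazulen-4α-yl 4-acetoxybenzoate
Conditions: (CH2O)n, N-methylanilinium trifluoroacetate, THF, reflux
Reagents that add atoms: formaldehyde (as paraformaldehyde) C=O
Why: Direct α-methylenation by Mannich condensation and elimination, in which the iminium ion from formaldehyde and N-methylaniline attacks the enol of the only ketone at C6, since C8 is a neopentyl position beside C8a, and the β-amino ketone loses the amine to give the exocyclic enone.

Step 11
Reactants: 16 3β-hydroxy-3α-isopropyl-8aβ-methyl-6-methylidene-7-oxodecahydroazulen-4α-yl 4-acetoxybenzoate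
Product: 17 3β,7α-dihydroxy-3α-isopropyl-8aβ-methyl-6-methylidenedecahydroazulen-4α-yl 4-acetoxybenzoate
Conditions: (R)-1-methyl-3,3-diphenyltetrahydro-1H,3H-pyrrolo[1,2-c][1,3,2]oxazaborole (0.5 equiv), catecholborane, toluene, −78 °C
Reagents that add atoms: none
Why: Corey–Bakshi–Shibata reduction under catalyst control, in which the (R)-oxazaborolidine, with the alkenyl arm (C6) as the large group, should direct hydride to the β-face of C7 and give the 7α (7S) allylic alcohol by 1,2-reduction.

Step 12
Reactants: 17 3β,7α-dihydroxy-3α-isopropyl-8aβ-methyl-6-methylidenedecahydroazulen-4α-yl 4-acetoxybenzoate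
Product: 18 ferugin, (3R,3aS,4S,7S,8aR)-3,7-dihydroxy-8a-methyl-6-methylidene-3-(propan-2-yl)decahydroazulen-4-yl 4-hydroxybenzoate
Conditions: K2CO3 (cat.), MeOH, 0 °C
Reagents that add atoms: none
Why: Base-catalysed transesterification in which the aryl acetate is far more electrophilic than the hindered secondary benzoate, whose carbonyl is further deactivated once the phenoxide forms, so only the acetyl group is lost.

Compound list
1 | 3-methylcyclopent-2-en-1-one | CC1=CC(=O)CC1 | starting material
2 | (R)-3-methylcyclopent-2-en-1-ol | CC1=C[C@H](O)CC1 | intermediate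
3 | cyclopentane-1,3-dione | O=C1CCC(=O)C1 | starting material
4 | chloro(diisopropyl)[(1R)-3-methylcyclopent-2-en-1-yloxy]silane (not isolated) | CC1=C[C@H](O[Si](Cl)(C(C)C)C(C)C)CC1 | intermediate
5 | 3-({diisopropyl[(1R)-3-methylcyclopent-2-en-1-yloxy]silyl}oxy)cyclopent-2-en-1-one | CC1=C[C@H](O[Si](OC2=CC(=O)CC2)(C(C)C)C(C)C)CC1 | intermediate
6 | silaketal-bridged cyclobutane photoadduct, 3α,4α-(diisopropylsilylenedioxy)-8aβ-methyl-4,8-cyclodecahydroazulen-7-one | C[C@@]12CC[C@H]3O[Si](C(C)C)(C(C)C)O[C@]4(CCC(=O)[C@H]14)[C@@H]23 | intermediate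
7 | 3α,4α-dihydroxy-8aβ-methyl-4,8-cyclodecahydroazulen-7-one, cyclobutanediol ketone (not isolated) | C[C@]12CC[C@@H](O)[C@H]1[C@]3(O)CCC(=O)[C@H]23 | intermediate
8 | cis-fused 3α-hydroxy-8aβ-methyloctahydroazulene-4,7-dione (H-3a β) | O=C1CCC(=O)[C@H]2[C@](C)(CC[C@H]2O)C1 | intermediate
9 | 8aβ-methyloctahydroazulene-3,4,7-trione (C3a labile) | O=C1CCC(=O)C2[C@](C)(CCC2=O)C1 | intermediate
10 | 4,7-bis(tert-butyldimethylsilyloxy)-8aβ-methyl-2,5,8,8a-tetrahydroazulen-3(1H)-one | C1(O[Si](C)(C)C(C)(C)C)=CCC(O[Si](C)(C)C(C)(C)C)=C2[C@](C)(CCC2=O)C1 | intermediate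
11 | 4,7-bis(tert-butyldimethylsilyloxy)-3α-isopropyl-8aβ-methyl-1,2,3,5,8,8a-hexahydroazulen-3β-ol (not isolated) | C1(O[Si](C)(C)C(C)(C)C)=CCC(O[Si](C)(C)C(C)(C)C)=C2[C@](C)(CC[C@@]2(O)C(C)C)C1 | intermediate
12 | trans-fused 3β-hydroxy-3α-isopropyl-8aβ-methyloctahydroazulene-4,7-dione (H-3a α) | C1CC(=O)[C@@H]2[C@](C)(CC[C@@]2(O)C(C)C)CC1=O | intermediate
13 | trans-fused 3β,4α-dihydroxy-3α-isopropyl-8aβ-methyloctahydroazulen-7-one | C1C[C@H](O)[C@@H]2[C@](C)(CC[C@@]2(O)C(C)C)CC1=O | intermediate
14 | 4-acetoxybenzoyl chloride | CC(=O)Oc1ccc(cc1)C(Cl)=O | starting material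
15 | 3β-hydroxy-3α-isopropyl-8aβ-methyl-7-oxodecahydroazulen-4α-yl 4-acetoxybenzoate | C1C[C@H](OC(=O)c2ccc(OC(C)=O)cc2)[C@@H]2[C@](C)(CC[C@@]2(O)C(C)C)CC1=O | intermediate
16 | 3β-hydroxy-3α-isopropyl-8aβ-methyl-6-methylidene-7-oxodecahydroazulen-4α-yl 4-acetoxybenzoate | C=C1C[C@H](OC(=O)c2ccc(OC(C)=O)cc2)[C@@H]2[C@](C)(CC[C@@]2(O)C(C)C)CC1=O | intermediate
17 | 3β,7α-dihydroxy-3α-isopropyl-8aβ-methyl-6-methylidenedecahydroazulen-4α-yl 4-acetoxybenzoate | C=C1C[C@H](OC(=O)c2ccc(OC(C)=O)cc2)[C@@H]2[C@](C)(CC[C@@]2(O)C(C)C)C[C@@H]1O | intermediate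
18 | ferugin, (3R,3aS,4S,7S,8aR)-3,7-dihydroxy-8a-methyl-6-methylidene-3-(propan-2-yl)decahydroazulen-4-yl 4-hydroxybenzoate | C=C1C[C@H](OC(=O)c2ccc(O)cc2)[C@@H]2[C@](C)(CC[C@@]2(O)C(C)C)C[C@@H]1O | target

Total step count: 12.
Longest linear sequence: 12 steps (1 → 18).

Steps most likely to fail

Step 3. The vinylogous silyl ester may be hydrolysed before or during irradiation, or ring closure may be too slow, so that the excited enone decays or dimerizes. Fallback, setting out from 2 and 3 and coming back at 8: alcohol 2 is alkylated with chloromethyl methyl sulfide (NaH, NaI, THF) to (1R)-3-methylcyclopent-2-en-1-yl (methylsulfanyl)methyl ether F1; sulfuryl chloride converts this into the chloromethyl ether F2; O-alkylation of dione 3 (iPr2NEt, CH2Cl2) gives the acetal-tethered vinylogous ester F3, a hydrolytically robust 3-alkoxy enone of a class well established in intramolecular [2+2] photocycloaddition. Irradiation as in step 3 should give the methylenedioxy-bridged photoadduct F4, and aqueous HCl in THF cleaves the acetal, after which the cyclobutanol opens by retro-aldol to 8.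

Step 7. The silyl group may sit on the C3 oxygen at the moment of addition so that the Grignard reagent attacks C4; facial selectivity at C3 may be poor; or the ketol may lose water on desilylation. Fallback, setting out from 8 and coming back at 12, with each oxygen handled by protection: tBuMe2SiCl and imidazole give the silyl ether F5. Ethylene glycol with pyridinium p-toluenesulfonate in refluxing benzene ketalizes only the unhindered C7 ketone and equilibrates C3a, giving the trans-fused dioxolane F6. NaBH4 attacks the C4 ketone anti to the C8a methyl to give the 4β-alcohol F7, which is capped with chloromethyl methyl ether and iPr2NEt as the methoxymethyl ether F8. Bu4NF frees the C3 alcohol F9, Dess–Martin oxidation gives the C3 ketone F10, and iPrMgCl with LaCl3·2LiCl adds anti to the angular methyl to give the tertiary carbinol F11. HCl in aqueous methanol removes acetal and ketal to give the diol ketone F12, and Dess–Martin oxidation of its only secondary alcohol returns 12.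

Step 11. Facial selectivity may be poor, because hydride delivery to the β-face of C7 runs against the C8a methyl and substrate control may override the catalyst to give the 7β-alcohol. Fallback, setting out from 16 and coming back at 18: enone 16 is reduced without a chiral catalyst (NaBH4, CeCl3·7H2O, MeOH, −78 °C; Luche reduction) to the substrate-preferred 7β-allylic alcohol F13. This is inverted by Mitsunobu reaction with 4-nitrobenzoic acid (PPh3, diisopropyl azodicarboxylate) to the 7α 4-nitrobenzoate F14. K2CO3 in methanol then removes the nitrobenzoate together with the aryl acetate and gives 18 directly.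

Further compounds
F1 | step 3 | (1R)-3-methylcyclopent-2-en-1-yl (methylsulfanyl)methyl ether | CC1=C[C@H](OCSC)CC1
F2 | step 3 | (1R)-3-methylcyclopent-2-en-1-yl chloromethyl ether | CC1=C[C@H](OCCl)CC1
F3 | step 3 | 3-{[(1R)-3-methylcyclopent-2-en-1-yloxy]methoxy}cyclopent-2-en-1-one | CC1=C[C@H](OCOC2=CC(=O)CC2)CC1
F4 | step 3 | 3α,4α-(methylenedioxy)-8aβ-methyl-4,8-cyclodecahydroazulen-7-one, methylenedioxy-bridged photoadduct | C[C@@]12CC[C@H]3OCO[C@]4(CCC(=O)[C@H]14)[C@@H]23
F5 | step 7 | cis-fused 3α-(tert-butyldimethylsilyloxy)-8aβ-methyloctahydroazulene-4,7-dione | C[C@]12CC[C@@H](O[Si](C)(C)C(C)(C)C)[C@H]1C(=O)CCC(=O)C2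
F6 | step 7 | trans-fused 3α-(tert-butyldimethylsilyloxy)-7,7-(ethylenedioxy)-8aβ-methyloctahydroazulen-4-one | C[C@]12CC[C@@H](O[Si](C)(C)C(C)(C)C)[C@@H]1C(=O)CCC3(OCCO3)C2
F7 | step 7 | trans-fused 3α-(tert-butyldimethylsilyloxy)-7,7-(ethylenedioxy)-8aβ-methyldecahydroazulen-4β-ol | C[C@]12CC[C@@H](O[Si](C)(C)C(C)(C)C)[C@@H]1[C@H](O)CCC3(OCCO3)C2
F8 | step 7 | 4β-methoxymethyl ether of F7 | C[C@]12CC[C@@H](O[Si](C)(C)C(C)(C)C)[C@@H]1[C@H](OCOC)CCC3(OCCO3)C2
F9 | step 7 | trans-fused 7,7-(ethylenedioxy)-4β-(methoxymethoxy)-8aβ-methyldecahydroazulen-3α-ol | C[C@]12CC[C@@H](O)[C@@H]1[C@H](OCOC)CCC3(OCCO3)C2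
F10 | step 7 | trans-fused 7,7-(ethylenedioxy)-4β-(methoxymethoxy)-8aβ-methyloctahydroazulen-3-one | C[C@]12CCC(=O)[C@@H]1[C@H](OCOC)CCC3(OCCO3)C2
F11 | step 7 | trans-fused 7,7-(ethylenedioxy)-3α-isopropyl-4β-(methoxymethoxy)-8aβ-methyldecahydroazulen-3β-ol | C[C@]12CC[C@@](O)(C(C)C)[C@@H]1[C@H](OCOC)CCC3(OCCO3)C2
F12 | step 7 | trans-fused 3β,4β-dihydroxy-3α-isopropyl-8aβ-methyloctahydroazulen-7-one | C[C@]12CC[C@@](O)(C(C)C)[C@@H]1[C@H](O)CCC(=O)C2
F13 | step 11 | 3β,7β-dihydroxy-3α-isopropyl-8aβ-methyl-6-methylidenedecahydroazulen-4α-yl 4-acetoxybenzoate | C=C1C[C@H](OC(=O)c2ccc(OC(C)=O)cc2)[C@@H]2[C@](C)(CC[C@@]2(O)C(C)C)C[C@H]1O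
F14 | step 11 | 3β-hydroxy-3α-isopropyl-8aβ-methyl-6-methylidene-7α-(4-nitrobenzoyloxy)decahydroazulen-4α-yl 4-acetoxybenzoate | C=C1C[C@H](OC(=O)c2ccc(OC(C)=O)cc2)[C@@H]2[C@](C)(CC[C@@]2(O)C(C)C)C[C@@H]1OC(=O)c1ccc(cc1)[N+](=O)[O-]
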